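Amounts first, as fractions of the charge. In the zeta run, which is the asked flask followed so far, Xa and Ty together miss about 13.0% of the charge from 6.00 h to 15.0 h. We take that share as a pool of dissolved Ty, while Xa gains 0.0383 h⁻¹.

| setting | zeta | gamma | flask |
|---|---|---|---|
| Ty | 0.20 M | 0.13 M | 0.20 M |
| Zo | 0.30 M | 0.30 M | 0.300 M |
| Qi | 4 mM | 4 mM | 4.00 mM |
| remark | the very flask that is asked about, followed so far | run made earlier |  |
| time |  |  | 40 h |

- zeta (time / h: Xa / %, Ty / %): 1.00: 1.4, 90.3; 3.00: 7.6, 80.1; 6.00: 20.1, 65.9; 8.00: 28.0, 59.5; 12.0: 45.3, 43.1; 15.0: 53.6, 32.6
- gamma (time / h: Xa / %, Ty / %): 2.50: 10.7, 72.6; 8.00: 44.4, 36.2; 15.0: 80.4, 0; 20.0: 93.5, 1.3; 30.0: 97.0, 0.5; 40.0: 98.1, 1.8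

(standard deviation of a reading: 1 percentage point)

1. amount of Xa at 40 h, in percent of the Ty charged
2. the change that raises the amount of Xa at 40 h, in percent of the Ty charged most ("none" if none brings more than 2 percentage points) (north-west / south-east / north-east / none)
3. amount of Xa at 40 h, in percent of the Ty charged, after north-west

- north-west: doubling the dissolution coefficient of Ty, all else as stated
- south-east: doubling the solubility of Ty, all else as stated
- north-east: doubling the amount of Zo, all else as stated

- given per volume of solution although it is solid: Ty
- the numbers in the tables scatter by 1 percentage point (one standard deviation)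
- at the start none of Ty is in solution

Dividing that gain by the pool and by the free Zo of the stretch, 0.226 M if Zo is used mole for mole, gives 1.30 M⁻¹ h⁻¹. We call this the clearing constant, the share of the pool turned into Xa per hour for each mole per litre of free Zo. Times Zo held fixed, it is a pseudo-first-order rate constant.

Carried on in a straight line from 3.00 h to 15.0 h, the Ty readings of the zeta run reach zero at about 23.2 h, which is our estimate. After that we let the pool only drain, and we call what still sits in it at 40 h the residue, our measure of the room left for any change. With Zo as charged the pool clears at 0.391 h⁻¹, and the residue comes to 0.0182%. But that answer leaves Zo at 0.100 M, so we go round again with the mean Zo of the tail, 0.113 M. The rate drops to 0.147 h⁻¹, the residue is 1.10%, and our own answer is 98.9%.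

Now the settings by hand. Doubling dissolution, taken as halving the time the solid lasts, gains 0.9 percentage points. Doubling solubility, taken as also doubling the pool, gains 0.7 points. Doubling Zo, added to the mean Zo of the tail, shrinks the residue and gains 1.1 points. Each stays under 2 points, so we choose none.

The forecast differs from our reckoning: it gives 94.5%, lower than our answer, then 96% after north-west, and north-east as best, on the ground “Doubling Zo speeds the reaction and shifts the equilibrium”.

The simulation gives 96.7%, 97.4% after north-west, and best: none. The gains are 0.68 points for north-west, 1 point for south-east and 1.3 points for north-east.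

    Zu + Zo → Xa (k = 3.90 × 10⁻⁴ M⁻¹ s⁻¹)
    Ty ⇌ Zu, rate k2*(cs2 - [Zu]) while solid is left; crystals form when [Zu] > cs2 (solubility = 40.0 mM, k = 1.30 × 10⁻⁴ s⁻¹)
    Ty + Qi → Dx (k = 0.0240 M⁻¹ s⁻¹)

At 40 h the flask holds Zu 1.28% against our residue of 1.10%, and Dx 2.00%, which our answer did not count. The neighbour charged with 0.80 M of Ty takes the same constant, with the pool held at zeta's amount, 0.0259 M. With Zo as charged, Xa comes to 50.8% of its charge, more than its 0.375 equiv of Zo can make. Going round with Zo falling leaves 25.8% of the Zo and Xa at 27.8%. At 40.0 h that neighbour holds Zo 23.3% of its own charge, and Ty 66.7% and Xa 28.8% of the Ty charged.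

All runs were computed from invented constants; noise was put on by code.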